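## Retrosynthetic overview

1. Target 19 ⇒ 18: cut C3–C11 and C12–C13 (radical 7-exo/5-exo cascade from the enolised C3-prenyl diketone); the seven-membered cage ring and the cyclopentane are formed last.
2. 18 ⇒ 16 ⇒ 15: remove the C3 prenyl group, then cut C5–C6 (6-endo radical cyclisation; exo H-atom delivery puts the C7 prenyl group endo); the carbocycle of the bicyclic core is formed second.
3. 15 ⇒ 13: remove geranyl from C5 (catalytic desymmetrisation of an achiral trione); this fixes C1, the stereocentre from which all others are relayed.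
4. 13 ⇒ 6 + 10: cut C1–C8 (Claisen rearrangement on a ketal-masked, non-aromatic phloroglucinol equivalent, making benzoyl-bearing C1 next to the CMe2 carbon).
5. 6 ⇒ acetophenone + ketal of dimethyl 3-oxopentanedioate (Claisen/Dieckmann); the trione ring is formed first.

Locants used throughout: C1 benzoyl-bearing carbon; C2, C4, C9 ring carbonyls; C3 between C2 and C4; C5 geranyl-bearing carbon; C6 CH2; C7 CH; C8 CMe2; C10 CH2 on C7; C11 CH bonded to C3; C12 CMe2; C13 CH(i-Pr); C14 CH2 on C3.

Step 7 is written for the ligand enantiomer that gives (S)-15.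

## Route

Step 1
Reactants: 1 dimethyl 3-oxopentanedioate; 2 ethane-1,2-diol
Product: 3 dimethyl 2,2'-(1,3-dioxolane-2,2-diyl)diacetate
Conditions: TsOH·H2O (5 mol%), PhMe, reflux, Dean–Stark
Reagents that add atoms: none
Why: Acid-catalysed ketalisation with azeotropic water removal masks the future C4 carbonyl as a dioxolane, so that the six-membered ring built next cannot aromatise to a phloroglucinol; no stereocentre is formed.

Step 2
Reactants: 3 dimethyl 2,2'-(1,3-dioxolane-2,2-diyl)diacetate; 4 acetophenone
Product: 6 8-benzoyl-1,4-dioxaspiro[4.5]decane-7,9-dione, via diketo ester 5 (not isolated)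
Conditions: NaH (3.0 equiv), THF, 0 → 65 °C; then 1 M HCl, 0 °C
Reagents that add atoms: none
Why: Crossed Claisen condensation of the acetophenone enolate with one ester gives diketo ester 5, whose doubly activated methylene closes onto the second ester in a Dieckmann-type six-ring acylation driven by formation of the stabilised triketonate; the product is achiral.

Step 3
Reactants: 7 (±)-lavandulol
Product: 9 isolavandulal [5-methyl-2-(propan-2-ylidene)hex-4-enal], via lavandulal 8 (not isolated)
Conditions: (n-Pr4N)RuO4 (5 mol%), NMO (1.5 equiv), 4 Å MS, CH2Cl2, rt; then DBU (0.2 equiv), rt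
Reagents that add atoms: none
Why: Ley–Griffith oxidation gives the β,γ-unsaturated aldehyde 8, whose acidic α-hydrogen lets DBU move the isopropenyl double bond into conjugation to the favoured tetrasubstituted enal, which removes the only stereocentre of the racemic alcohol.

Step 4
Reactants: 9 isolavandulal
Product: 10 isolavandulol [5-methyl-2-(propan-2-ylidene)hex-4-en-1-ol]
Conditions: NaBH4, CeCl3·7H2O, MeOH, 0 °C
Reagents that add atoms: none
Why: Luche reduction delivers hydride 1,2 to the hindered enal and gives the primary allylic alcohol without conjugate reduction or alkene migration.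

Step 5
Reactants: 6 8-benzoyl-1,4-dioxaspiro[4.5]decane-7,9-dione; 10 isolavandulol
Product: 12 8-benzoyl-8-(2,6-dimethyl-3-methylidenehept-5-en-2-yl)-1,4-dioxaspiro[4.5]decane-7,9-dione, via allyl enol ether 11 (not isolated)
Conditions: PPh3, DIAD, PhMe, 0 °C → rt; then 130 °C (sealed tube)
Reagents that add atoms: none
Why: Mitsunobu O-alkylation of the strongly acidic triketone enol gives allyl vinyl ether 11, which on heating undergoes a Claisen rearrangement ([3,3]-sigmatropic shift) that bonds the CMe2 terminus of the allyl unit to C1, the only possible terminus because the masked ring is not aromatic, so the benzoyl-bearing quaternary C1 and the adjacent quaternary C8 are made together; either O-alkyl regioisomer (ring or benzoyl oxygen) converges on the same product and no stereocentre arises because the ring keeps its mirror plane.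

Step 6
Reactants: 12 8-benzoyl-8-(2,6-dimethyl-3-methylidenehept-5-en-2-yl)-1,4-dioxaspiro[4.5]decane-7,9-dione
Product: 13 2-benzoyl-2-(2,6-dimethyl-3-methylidenehept-5-en-2-yl)cyclohexane-1,3,5-trione
Conditions: 0.5 M aq HCl, THF, 0 °C → rt
Reagents that add atoms: water, O
Why: Mild aqueous acid hydrolyses the dioxolane (assisted by the two β-carbonyl groups) to unveil the C4 carbonyl, and because C1 is quaternary the ring cannot tautomerise to an arene, leaving an achiral vinylogous acid whose enolisable carbons C3 and C5 are enantiotopic.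

Step 7
Reactants: 13 2-benzoyl-2-(2,6-dimethyl-3-methylidenehept-5-en-2-yl)cyclohexane-1,3,5-trione; 14 geranyl acetate
Product: 15 (6S)-6-benzoyl-6-(2,6-dimethyl-3-methylidenehept-5-en-2-yl)-2-geranyl-3-hydroxycyclohex-2-ene-1,5-dione
Conditions: Pd2(dba)3·CHCl3 (2.5 mol%), DACH-phenyl Trost ligand (7.5 mol%, used as whichever enantiomer delivers (S)-15), Et3N (1.1 equiv), CH2Cl2, 0 °C
Reagents that add atoms: none
Why: Proposed new method: Tsuji–Trost asymmetric allylic alkylation used as a desymmetrisation, in which the chiral zerovalent palladium complex ionises geranyl acetate and the symmetric vinylogous-acid anion of 13 attacks the unsubstituted terminus of the π-geranyl ligand through only one of its two enantiotopic carbons, so that C-geranylation at C5 makes C1 an (S)-configured stereocentre; the closest known reaction type is the palladium-catalysed asymmetric allylic alkylation of prochiral cyclic 1,3-dicarbonyl nucleophiles with diamide–bisphosphine ligands, and the soft outer-sphere attack keeps the E-alkene and the linear regiochemistry.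

Step 8
Reactants: 15 (6S)-6-benzoyl-6-(2,6-dimethyl-3-methylidenehept-5-en-2-yl)-2-geranyl-3-hydroxycyclohex-2-ene-1,5-dione
Product: 16 (1S,5R,7R)-1-benzoyl-5-geranyl-8,8-dimethyl-7-prenylbicyclo[3.3.1]nonane-2,4,9-trione (prenyl endo)
Conditions: Mn(OAc)3·2H2O (2.2 equiv), cyclohexa-1,4-diene (5 equiv), degassed EtOH, rt
Reagents that add atoms: none
Why: Mn(OAc)3-mediated oxidative free-radical cyclisation in which the more electron-rich 2-alkyl-1,3-dione enol is oxidised to the tertiary C5 radical, which adds 6-endo to the CH2 terminus of the 1,1-disubstituted alkene to close the carbocycle and fix C5 (the bridge can only form on the face carrying the tether), and the resulting tertiary C7 radical takes a hydrogen atom from cyclohexa-1,4-diene on its open exo face so that the prenyl group ends endo (syn to C3), giving (7R).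

Step 9
Reactants: 16 (1S,5R,7R)-1-benzoyl-5-geranyl-8,8-dimethyl-7-prenylbicyclo[3.3.1]nonane-2,4,9-trione; 17 prenyl acetate
Product: 18 (1R,5R,7R)-1-benzoyl-5-geranyl-4-hydroxy-8,8-dimethyl-3,7-diprenylbicyclo[3.3.1]non-3-ene-2,9-dione
Conditions: Pd(PPh3)4 (5 mol%), Et3N (1.2 equiv), THF, 40 °C
Reagents that add atoms: none
Why: Tsuji–Trost allylation of the only remaining acidic position, the C3 methylene of the cyclic 1,3-diketone, whose soft enolate attacks the unsubstituted terminus of the π-prenyl complex to give the linear C-prenyl product (O-allylation is reversible under the catalyst); no new configurationally stable stereocentre is formed, and the change of the C1 descriptor only reflects changed priorities.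

Step 10
Reactants: 18 (1R,5R,7R)-1-benzoyl-5-geranyl-4-hydroxy-8,8-dimethyl-3,7-diprenylbicyclo[3.3.1]non-3-ene-2,9-dione
Product: 19 CNP0155129.3 [(1S,3S,5R,7R,11S,13S)-configured cage trione: 18 with new C3–C11 and C12–C13 bonds and an isopropyl group on C13]
Conditions: Mn(OAc)3·2H2O (2.2 equiv), cyclohexa-1,4-diene (3 equiv), degassed EtOH (0.01 M), 40 °C
Reagents that add atoms: none
Why: Biomimetic Mn(OAc)3-mediated radical cascade in which the C3 radical of the enolised diketone adds 7-exo to the proximal carbon of the endo prenyl group (C3–C11, necessarily from the endo face and with the CMe2 terminus turned away from the C8 gem-dimethyl group, which sets C3 and C11), the tertiary C12 radical then closes 5-exo onto the C3 prenyl group through a chair-like Beckwith–Houk transition state that places the new substituent trans to C10 (sets C13), and the last tertiary radical is reduced to the isopropyl group by hydrogen-atom transfer from cyclohexa-1,4-diene.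

## Compound list

1 | dimethyl 3-oxopentanedioate | COC(=O)CC(=O)CC(=O)OC | starting material
2 | ethane-1,2-diol | OCCO | starting material
3 | dimethyl 2,2'-(1,3-dioxolane-2,2-diyl)diacetate | COC(=O)CC1(CC(=O)OC)OCCO1 | intermediate
4 | acetophenone | CC(=O)c1ccccc1 | starting material
5 | methyl 2-[2-(2,4-dioxo-4-phenylbutyl)-1,3-dioxolan-2-yl]acetate (diketo ester, not isolated) | COC(=O)CC1(CC(=O)CC(=O)c2ccccc2)OCCO1 | intermediate
6 | 8-benzoyl-1,4-dioxaspiro[4.5]decane-7,9-dione (achiral) | O=C(c1ccccc1)C1C(=O)CC2(CC1=O)OCCO2 | intermediate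
7 | (±)-lavandulol [5-methyl-2-(prop-1-en-2-yl)hex-4-en-1-ol] | CC(C)=CCC(CO)C(C)=C | starting material
8 | lavandulal [5-methyl-2-(prop-1-en-2-yl)hex-4-enal] (not isolated) | CC(C)=CCC(C=O)C(C)=C | intermediate
9 | isolavandulal [5-methyl-2-(propan-2-ylidene)hex-4-enal] | CC(C)=CCC(C=O)=C(C)C | intermediate
10 | isolavandulol [5-methyl-2-(propan-2-ylidene)hex-4-en-1-ol] | CC(C)=CCC(CO)=C(C)C | intermediate
11 | 8-benzoyl-9-{[5-methyl-2-(propan-2-ylidene)hex-4-en-1-yl]oxy}-1,4-dioxaspiro[4.5]dec-8-en-7-one (allyl enol ether, not isolated) | O=C(c1ccccc1)C1=C(OCC(CC=C(C)C)=C(C)C)CC2(CC1=O)OCCO2 | intermediate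
12 | 8-benzoyl-8-(2,6-dimethyl-3-methylidenehept-5-en-2-yl)-1,4-dioxaspiro[4.5]decane-7,9-dione (achiral) | O=C(c1ccccc1)C1(C(C)(C)C(=C)CC=C(C)C)C(=O)CC2(CC1=O)OCCO2 | intermediate
13 | 2-benzoyl-2-(2,6-dimethyl-3-methylidenehept-5-en-2-yl)cyclohexane-1,3,5-trione (achiral) | O=C(c1ccccc1)C1(C(C)(C)C(=C)CC=C(C)C)C(=O)CC(=O)CC1=O | intermediate
14 | geranyl acetate [(2E)-3,7-dimethylocta-2,6-dien-1-yl acetate] | CC(C)=CCC/C(C)=C/COC(C)=O | starting material
15 | (6S)-6-benzoyl-6-(2,6-dimethyl-3-methylidenehept-5-en-2-yl)-2-[(2E)-3,7-dimethylocta-2,6-dien-1-yl]-3-hydroxycyclohex-2-ene-1,5-dione | CC(C)=CCC/C(C)=C/CC1=C(O)CC(=O)[C@@](C(=O)c2ccccc2)(C1=O)C(C)(C)C(=C)CC=C(C)C | intermediate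
16 | (1S,5R,7R)-1-benzoyl-5-[(2E)-3,7-dimethylocta-2,6-dien-1-yl]-8,8-dimethyl-7-(3-methylbut-2-en-1-yl)bicyclo[3.3.1]nonane-2,4,9-trione (7-prenyl endo) | CC(C)=CCC/C(C)=C/C[C@]12C[C@@H](CC=C(C)C)C(C)(C)[C@](C(=O)c3ccccc3)(C1=O)C(=O)CC2=O | intermediate
17 | prenyl acetate (3-methylbut-2-en-1-yl acetate) | CC(C)=CCOC(C)=O | starting material
18 | (1R,5R,7R)-1-benzoyl-5-[(2E)-3,7-dimethylocta-2,6-dien-1-yl]-4-hydroxy-8,8-dimethyl-3,7-bis(3-methylbut-2-en-1-yl)bicyclo[3.3.1]non-3-ene-2,9-dione | CC(C)=CCC/C(C)=C/C[C@]12C[C@@H](CC=C(C)C)C(C)(C)[C@](C(=O)c3ccccc3)(C1=O)C(=O)C(CC=C(C)C)=C2O | intermediate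
19 | CNP0155129.3, (1S,3S,5R,7R,11S,13S) cage trione (locants as defined above) | CC(C)=CCC/C(C)=C/C[C@@]12C[C@H]3C[C@H]4C(C)(C)[C@H](C(C)C)C[C@]4(C1=O)C(=O)[C@@](C(=O)c1ccccc1)(C2=O)C3(C)C | target

## Summary

Total step count: 10. Longest linear sequence: 8 steps (1, 2, 5, 6, 7, 8, 9, 10); steps 3 and 4 make the side branch.

Stereocentres: C1 is set in step 7; C5 and C7 in step 8; C3, C11 and C13 in step 10. None is touched afterwards.

Three steps most likely to fail:

Step 7 (enantioselectivity of the desymmetrising geranylation; mono- versus bis-allylation). Fallback, setting out from 13 and returning at 15: condense 13 with (S)-1-phenylethylamine (PhMe, 4 Å MS) to the two diastereomeric vinylogous amides, separate them and keep the (S)-1-phenylethylamine vinylogous amide F1, whose enaminone lies on the C2–C3–C4 side (the other diastereomer is hydrolysed back to 13). Double deprotonation of F1 with LiN(i-Pr)2 (THF, −78 °C) and alkylation with geranyl bromide occurs at C5, the only enolisable ring carbon left, giving the C-geranyl vinylogous amide F2. Hydrolysis of F2 with aqueous HCl in THF gives 15.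

Step 8 (site selectivity, C5 against C3, and fate of the tertiary C7 radical). Fallback, setting out from 13 and returning at 16: cyclise the achiral trione 13 itself under the step 8 conditions, where C3 and C5 are equivalent so no site problem exists. Resolve the racemic product through its quinidine or quinine salt, whichever leads to the (7R) series, to obtain the bridgehead-unsubstituted bicyclic trione F3. Methylate with TMSCHN2 and separate the 2-methoxy enol ether F4. Lithiate the C5 bridgehead (LiN(i-Pr)2, THF, −78 °C) and alkylate with geranyl bromide to give the 5-geranyl enol ether F5. Cleave the methyl ether of F5 with LiCl in DMSO at 120 °C to reach 16.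

Step 10 (slow 7-exo closure competing with premature reduction or oxidation of the radicals). Fallback, setting out from 18 and returning at 19: iodinate C3 with N-iodosuccinimide (CH2Cl2, 0 °C) to the 3-iodo-3-prenyl diketone F6. Then generate the same C3 radical by iodine-atom abstraction under reductive chain conditions (Et3B/air, (Me3Si)3SiH, PhH, rt). No oxidant is present, the cascade runs as in step 10, and the last radical is quenched by the silane to give 19.

Further compounds
F1 | step 7 | (S)-1-phenylethylamine vinylogous amide of 13, diastereomer with the enaminone on the C2–C3–C4 side | C1C(N[C@@H](C)c2ccccc2)=CC(=O)[C@@](C(=O)c3ccccc3)(C1=O)C(C)(C)C(=C)CC=C(C)C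
F2 | step 7 | C5-geranyl vinylogous amide (C5 epimer mixture, inconsequential) | CC(C)=CCC/C(C)=C/CC1C(N[C@@H](C)c2ccccc2)=CC(=O)[C@@](C(=O)c3ccccc3)(C1=O)C(C)(C)C(=C)CC=C(C)C
F3 | step 8 | 1-benzoyl-8,8-dimethyl-7-endo-prenylbicyclo[3.3.1]nonane-2,4,9-trione with H at C5 (same absolute configuration as 16) | [C@H]12C[C@@H](CC=C(C)C)C(C)(C)[C@](C(=O)c3ccccc3)(C1=O)C(=O)CC2=O
F4 | step 8 | 2-methoxy enol ether of F3 | [C@H]12C[C@@H](CC=C(C)C)C(C)(C)[C@](C(=O)c3ccccc3)(C1=O)C(OC)=CC2=O
F5 | step 8 | 5-geranyl 2-methoxy enol ether | CC(C)=CCC/C(C)=C/C[C@]12C[C@@H](CC=C(C)C)C(C)(C)[C@](C(=O)c3ccccc3)(C1=O)C(OC)=CC2=O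
F6 | step 10 | 3-iodo-3-prenyl diketone from 18 (C3 configuration inconsequential) | CC(C)=CCC/C(C)=C/C[C@]12C[C@@H](CC=C(C)C)C(C)(C)[C@](C(=O)c3ccccc3)(C1=O)C(=O)C(I)(CC=C(C)C)C2=O
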